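**Strategy**

The plan cuts the O1–C5 bond of the oxolane (O1, C2, C3 carrying the guaiacylmethyl group, C4 carrying the carbinol, C5). C4 bears two oxygenated one-carbon arms, ring C5 and the carbinol carbon; joined through one oxygen as an oxetane they are enantiotopic. In step 6 a chiral cobalt–salen Lewis acid lets the allylic hydroxyl of an achiral 2-(oxetan-3-yl)cinnamyl alcohol open one oxetane CH2: this closes the oxolane, fixes C4 and releases the other arm as CH2OH. The surviving exocyclic alkene carbon is the future C3, set trans by hydroxyl-directed hydrogenation; the carbinol centre comes last, by aryl addition, oxidation and reagent-controlled reduction.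

Key step: step 6

Remark on locants: the overview numbers the oxolane so that C4 bears the carbinol; the systematic names below follow nomenclature rules, in which that carbon is position 3.

Remark on configuration: no structure needed correcting; the (3S,4E) alcohol 10 has the spatial arrangement required in the target, and the same carbon is named (R) from aldehyde 12 onward only because substituent priorities change. The target is (S) at the carbinol and (3R,4R), trans, in the ring.

Assumption: the sense of induction of the cobalt catalyst on this substrate cannot be predicted with certainty; the (R,R) complex is written, and its mirror image would be used if it favoured the (3R) alcohol.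

**Route**

Step 1
Reactants: 1 oxetan-3-one; 2 triethyl phosphonoacetate
Product: 3 ethyl 2-(oxetan-3-ylidene)acetate
Conditions: NaH, THF, 0 °C → rt
Reagents that add atoms: none
Why: Horner–Wadsworth–Emmons olefination of the unhindered strained ketone with the stabilised phosphonate anion; no alkene geometry arises because the oxetane is symmetric.

Step 2
Reactants: 3 ethyl 2-(oxetan-3-ylidene)acetate
Product: 4 ethyl 2-(oxetan-3-yl)acetate
Conditions: H2 (1 atm), 10% Pd/C, EtOAc, rt
Reagents that add atoms: none
Why: Heterogeneous catalytic hydrogenation of the electron-poor exocyclic alkene under neutral conditions, which the oxetane should survive.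

Step 3
Reactants: 4 ethyl 2-(oxetan-3-yl)acetate; 5 4-(benzyloxy)-3-methoxybenzaldehyde
Product: 6 ethyl 3-[4-(benzyloxy)-3-methoxyphenyl]-3-hydroxy-2-(oxetan-3-yl)propanoate (racemic mixture of diastereomers)
Conditions: LiN(i-Pr)2, THF, −78 °C; then 5, −78 °C; aq NH4Cl
Reagents that add atoms: none
Why: Aldol addition of the lithium ester enolate to the non-enolisable aldehyde (the oxetane oxygen is gamma to the enolate carbon, so no beta-elimination is open); the two new stereocentres are left uncontrolled because both are destroyed in step 4.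

Step 4
Reactants: 6 ethyl 3-[4-(benzyloxy)-3-methoxyphenyl]-3-hydroxy-2-(oxetan-3-yl)propanoate
Product: 8 ethyl (E)-3-[4-(benzyloxy)-3-methoxyphenyl]-2-(oxetan-3-yl)prop-2-enoate, via benzylic mesylate 7 (not isolated)
Conditions: MsCl, Et3N, CH2Cl2, 0 °C; then DBU, rt
Reagents that add atoms: none
Why: Mesylation of the benzylic hydroxyl and base-induced E1cB elimination across the acidic alpha C–H should give the conjugated ester, mainly as the (E)-isomer with aryl anti to the ester; any (Z)-isomer is removed by chromatography, although it would converge on the same oxolane after steps 6 and 7.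

Step 5
Reactants: 8 ethyl (E)-3-[4-(benzyloxy)-3-methoxyphenyl]-2-(oxetan-3-yl)prop-2-enoate
Product: 9 (E)-3-[4-(benzyloxy)-3-methoxyphenyl]-2-(oxetan-3-yl)prop-2-en-1-ol
Conditions: i-Bu2AlH (2.5 equiv), CH2Cl2, −78 °C; aq KNaC4H4O6, cold quench
Reagents that add atoms: none
Why: 1,2-Reduction of the conjugated ester by the aluminium hydride gives the allylic alcohol with retention of alkene geometry; the oxetane should tolerate the reagent at −78 °C.

Step 6
Reactants: 9 (E)-3-[4-(benzyloxy)-3-methoxyphenyl]-2-(oxetan-3-yl)prop-2-en-1-ol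
Product: 10 {(3S,4E)-4-[4-(benzyloxy)-3-methoxybenzylidene]oxolan-3-yl}methanol
Conditions: (R,R)-(salen)Co(OTf) (5 mol%; salen = N,N'-bis(3,5-di-tert-butylsalicylidene)cyclohexane-1,2-diaminate), MeCN, 23 °C
Reagents that add atoms: none
Why: The cationic complex of trivalent cobalt binds the oxetane oxygen as a Lewis acid, the allylic hydroxyl attacks one oxetane CH2 from the backside in an SN2 displacement that forms O1–C5, and proton transfer releases the other arm as CH2OH. The closest known reaction type is the cobalt–salen-catalysed enantioselective intramolecular opening of 3-substituted oxetanes by a tethered alcohol to give oxolanes, applied here to a tether that contains an sp2 carbon. The oxolane closes in the 5-exo-tet mode, the breaking C–O bond lying outside the new ring. The single new stereocentre, the former oxetane C3, is controlled by the chiral salen ligand, which distinguishes the two enantiotopic CH2 groups. The step needs enantiotopic-group selectivity only: the substrate is achiral, carries one nucleophile, cannot be attacked at the oxetane methine for geometric reasons, and the mild Lewis acid should neither ionise the electron-rich cinnamyl alcohol nor let the arene compete with the hydroxyl.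

Step 7
Reactants: 10 {(3S,4E)-4-[4-(benzyloxy)-3-methoxybenzylidene]oxolan-3-yl}methanol
Product: 11 {(3S,4R)-4-[4-(benzyloxy)-3-methoxybenzyl]oxolan-3-yl}methanol
Conditions: [Ir(cod)(PCy3)(py)]PF6 (5 mol%), H2 (1 atm), CH2Cl2, rt
Reagents that add atoms: none
Why: Hydroxyl-directed homogeneous hydrogenation with the cationic complex of monovalent iridium: the CH2OH group (pushed out of the alkene plane by allylic strain with the syn aryl group) binds the metal and hydrogen is delivered to the face it occupies, so the new C–H is cis to CH2OH and the benzyl group ends up trans; the aryl benzyl ether is not cleaved by this catalyst.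

Step 8
Reactants: 11 {(3S,4R)-4-[4-(benzyloxy)-3-methoxybenzyl]oxolan-3-yl}methanol
Product: 12 (3R,4R)-4-[4-(benzyloxy)-3-methoxybenzyl]oxolane-3-carbaldehyde
Conditions: Dess–Martin periodinane, CH2Cl2, 0 °C → rt
Reagents that add atoms: none
Why: Dess–Martin oxidation gives the aldehyde under non-basic conditions, so the alpha stereocentre should not epimerise (and the trans isomer is in any case the more stable one).

Step 9
Reactants: 13 2,6-dimethoxyphenol
Product: 14 4-bromo-2,6-dimethoxyphenol
Conditions: NBS, CHCl3, −45 °C → rt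
Reagents that add atoms: N-bromosuccinimide, O=C1CCC(=O)N1Br
Why: Electrophilic aromatic bromination of a phenol whose two ortho positions are blocked by methoxy groups should go para to the hydroxyl.

Step 10
Reactants: 14 4-bromo-2,6-dimethoxyphenol
Product: 15 2-(benzyloxy)-5-bromo-1,3-dimethoxybenzene
Conditions: BnBr, K2CO3, DMF, rt
Reagents that add atoms: benzyl bromide, BrCc1ccccc1
Why: Williamson ether synthesis of the phenoxide with a reactive benzylic halide.

Step 11
Reactants: 15 2-(benzyloxy)-5-bromo-1,3-dimethoxybenzene; 12 (3R,4R)-4-[4-(benzyloxy)-3-methoxybenzyl]oxolane-3-carbaldehyde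
Product: 17 [4-(benzyloxy)-3,5-dimethoxyphenyl]{(3R,4R)-4-[4-(benzyloxy)-3-methoxybenzyl]oxolan-3-yl}methanol (both carbinol epimers), via arylmagnesium bromide 16 (not isolated)
Conditions: Mg turnings (cat. I2), THF, 50 °C; then 12, THF, −78 → 0 °C; aq NH4Cl
Reagents that add atoms: none
Why: Magnesium insertion and Grignard 1,2-addition to the aldehyde form the aryl–carbinol bond; the carbinol configuration is not controlled here (Felkin–Anh addition is expected to favour the unwanted epimer) because the centre is erased in step 12.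

Step 12
Reactants: 17 [4-(benzyloxy)-3,5-dimethoxyphenyl]{(3R,4R)-4-[4-(benzyloxy)-3-methoxybenzyl]oxolan-3-yl}methanol (both carbinol epimers)
Product: 18 [4-(benzyloxy)-3,5-dimethoxyphenyl]{(3R,4R)-4-[4-(benzyloxy)-3-methoxybenzyl]oxolan-3-yl}methanone
Conditions: Dess–Martin periodinane, CH2Cl2, 0 °C → rt
Reagents that add atoms: none
Why: Dess–Martin oxidation of the secondary benzylic alcohol converges both epimers on one aryl ketone; epimerisation alpha to the ketone could only give the less stable cis diastereomer, not the enantiomer.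

Step 13
Reactants: 18 [4-(benzyloxy)-3,5-dimethoxyphenyl]{(3R,4R)-4-[4-(benzyloxy)-3-methoxybenzyl]oxolan-3-yl}methanone
Product: 19 (S)-[4-(benzyloxy)-3,5-dimethoxyphenyl]{(3R,4R)-4-[4-(benzyloxy)-3-methoxybenzyl]oxolan-3-yl}methanol
Conditions: (R)-2-methyl-CBS-oxazaborolidine (20 mol%), BH3·SMe2, THF, −20 °C; MeOH quench
Reagents that add atoms: none
Why: Corey–Bakshi–Shibata reduction: with the aryl group as the large substituent the (R)-oxazaborolidine should deliver hydride to the face that gives the (S)-carbinol, and the Felkin–Anh preference of the substrate (benzyl-bearing ring carbon anti to the incoming hydride) points the same way, so reagent and substrate control are matched.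

Step 14
Reactants: 19 (S)-[4-(benzyloxy)-3,5-dimethoxyphenyl]{(3R,4R)-4-[4-(benzyloxy)-3-methoxybenzyl]oxolan-3-yl}methanol
Product: 20 (S)-(4-hydroxy-3,5-dimethoxyphenyl)[(3R,4R)-4-(4-hydroxy-3-methoxybenzyl)oxolan-3-yl]methanol
Conditions: H2 (1 atm), 10% Pd/C, EtOAc, rt, stopped at full conversion
Reagents that add atoms: none
Why: Hydrogenolysis of the two aryl benzyl ethers over palladium under neutral conditions should be much faster than cleavage of the secondary benzylic C–OH bond, and no acid is present that could trigger cyclisation onto the other arene.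

**Compound list**

1 | oxetan-3-one | O=C1COC1 | starting material
2 | triethyl phosphonoacetate | CCOC(=O)CP(=O)(OCC)OCC | starting material
3 | ethyl 2-(oxetan-3-ylidene)acetate | CCOC(=O)C=C1COC1 | intermediate
4 | ethyl 2-(oxetan-3-yl)acetate | CCOC(=O)CC1COC1 | intermediate
5 | 4-(benzyloxy)-3-methoxybenzaldehyde | COc1cc(C=O)ccc1OCc1ccccc1 | starting material
6 | ethyl 3-[4-(benzyloxy)-3-methoxyphenyl]-3-hydroxy-2-(oxetan-3-yl)propanoate (racemic mixture of diastereomers) | CCOC(=O)C(C1COC1)C(O)c1ccc(OCc2ccccc2)c(OC)c1 | intermediate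
7 | ethyl 3-[4-(benzyloxy)-3-methoxyphenyl]-3-(methanesulfonyloxy)-2-(oxetan-3-yl)propanoate (not isolated) | CCOC(=O)C(C1COC1)C(OS(C)(=O)=O)c1ccc(OCc2ccccc2)c(OC)c1 | intermediate
8 | ethyl (E)-3-[4-(benzyloxy)-3-methoxyphenyl]-2-(oxetan-3-yl)prop-2-enoate | COc1cc(/C=C(/C(=O)OCC)C2COC2)ccc1OCc1ccccc1 | intermediate
9 | (E)-3-[4-(benzyloxy)-3-methoxyphenyl]-2-(oxetan-3-yl)prop-2-en-1-ol | COc1cc(/C=C(/CO)C2COC2)ccc1OCc1ccccc1 | intermediate
10 | {(3S,4E)-4-[4-(benzyloxy)-3-methoxybenzylidene]oxolan-3-yl}methanol | COc1cc(/C=C2/COC[C@@H]2CO)ccc1OCc1ccccc1 | intermediate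
11 | {(3S,4R)-4-[4-(benzyloxy)-3-methoxybenzyl]oxolan-3-yl}methanol | COc1cc(C[C@H]2COC[C@@H]2CO)ccc1OCc1ccccc1 | intermediate
12 | (3R,4R)-4-[4-(benzyloxy)-3-methoxybenzyl]oxolane-3-carbaldehyde | COc1cc(C[C@H]2COC[C@@H]2C=O)ccc1OCc1ccccc1 | intermediate
13 | 2,6-dimethoxyphenol | COc1cccc(OC)c1O | starting material
14 | 4-bromo-2,6-dimethoxyphenol | COc1cc(Br)cc(OC)c1O | intermediate
15 | 2-(benzyloxy)-5-bromo-1,3-dimethoxybenzene | COc1cc(Br)cc(OC)c1OCc1ccccc1 | intermediate
16 | [4-(benzyloxy)-3,5-dimethoxyphenyl]magnesium bromide (not isolated) | COc1cc([Mg]Br)cc(OC)c1OCc1ccccc1 | intermediate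
17 | [4-(benzyloxy)-3,5-dimethoxyphenyl]{(3R,4R)-4-[4-(benzyloxy)-3-methoxybenzyl]oxolan-3-yl}methanol (both carbinol epimers) | COc1cc(C[C@H]2COC[C@@H]2C(O)c2cc(OC)c(OCc3ccccc3)c(OC)c2)ccc1OCc1ccccc1 | intermediate
18 | [4-(benzyloxy)-3,5-dimethoxyphenyl]{(3R,4R)-4-[4-(benzyloxy)-3-methoxybenzyl]oxolan-3-yl}methanone | COc1cc(C[C@H]2COC[C@@H]2C(=O)c2cc(OC)c(OCc3ccccc3)c(OC)c2)ccc1OCc1ccccc1 | intermediate
19 | (S)-[4-(benzyloxy)-3,5-dimethoxyphenyl]{(3R,4R)-4-[4-(benzyloxy)-3-methoxybenzyl]oxolan-3-yl}methanol | COc1cc(C[C@H]2COC[C@@H]2[C@H](O)c2cc(OC)c(OCc3ccccc3)c(OC)c2)ccc1OCc1ccccc1 | intermediate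
20 | (S)-(4-hydroxy-3,5-dimethoxyphenyl)[(3R,4R)-4-(4-hydroxy-3-methoxybenzyl)oxolan-3-yl]methanol | COc1cc(C[C@H]2COC[C@@H]2[C@H](O)c2cc(OC)c(O)c(OC)c2)ccc1O | target

**Step count and risks**

Total step count: 14. Longest linear sequence: 12 steps (steps 1–8 and 11–14, counted from oxetan-3-one 1).

Steps most likely to fail:

1. Step 6. The catalyst may differentiate the two oxetane CH2 groups poorly with the sp2-containing tether, or turn over slowly, so that the alcohol forms with low enantiomeric purity. Fallback, setting out from 9: the ring is closed without asymmetric induction by a catalytic amount of diphenyl hydrogen phosphate in toluene at room temperature to give the racemic benzylidene oxolane alcohol F1. F1 is then resolved by lipase-catalysed transesterification (Burkholderia cepacia lipase, vinyl acetate, t-BuOMe, rt) taken to roughly half conversion. If the enzyme acylates the unwanted enantiomer, the mirror-image acetate F2 is separated on silica from unreacted 10. If it prefers the wanted enantiomer, the acetate F3 derived from 10 is isolated and methanolysed (K2CO3, MeOH) to 10. Either way the route is rejoined at 10.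

2. Step 7. Weak binding of the hydroxyl to iridium could lead to poor facial selectivity, or the alkene could migrate into the ring before it is reduced. Fallback, setting out from 10: the hydroxyl is silylated (TBSCl, imidazole, DMF) to the silyl ether F4 so that it no longer directs. The trisubstituted aryl alkene is then reduced under catalyst control by asymmetric hydrogenation with a chiral phosphine–oxazoline complex of monovalent iridium, [Ir(cod)(L)]BArF (L = 4-tert-butyl-2-[2-(diphenylphosphino)phenyl]-4,5-dihydrooxazole, BArF = tetrakis[3,5-bis(trifluoromethyl)phenyl]borate; H2 50 bar, CH2Cl2). The ligand enantiomer is chosen to add hydrogen to the face of the CH2O substituent, which should give the trans silyl ether F5. Bu4NF in THF then returns the route at 11.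

3. Step 14. Once a phenol is freed, over-reduction could remove the benzylic hydroxyl by C–O hydrogenolysis. Fallback, setting out from 18: both benzyl ethers are hydrogenolysed at the ketone stage (H2, 10% Pd/C, EtOAc), where no benzylic C–O bond is present, to give the bisphenol ketone F6. F6 is silylated (TBSCl, imidazole, DMF) to the bis-silyl ketone F7. F7 is reduced as in step 13 ((R)-2-methyl-CBS-oxazaborolidine, BH3·SMe2) to the bis-silyl (S)-carbinol F8. Bu4NF buffered with AcOH in THF at 0 °C then frees both phenols and returns the route at 20.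

**Further compounds**

F1 | step 6 | racemic {(4E)-4-[4-(benzyloxy)-3-methoxybenzylidene]oxolan-3-yl}methanol | COc1cc(/C=C2/COCC2CO)ccc1OCc1ccccc1
F2 | step 6 | {(3S,4E)-4-[4-(benzyloxy)-3-methoxybenzylidene]oxolan-3-yl}methyl acetate (acetate of the mirror image of 10) | COc1cc(/C=C2/COC[C@H]2COC(C)=O)ccc1OCc1ccccc1
F3 | step 6 | {(3R,4E)-4-[4-(benzyloxy)-3-methoxybenzylidene]oxolan-3-yl}methyl acetate (acetate of 10) | COc1cc(/C=C2/COC[C@@H]2COC(C)=O)ccc1OCc1ccccc1
F4 | step 7 | tert-butyl({(3R,4E)-4-[4-(benzyloxy)-3-methoxybenzylidene]oxolan-3-yl}methoxy)dimethylsilane | COc1cc(/C=C2/COC[C@@H]2CO[Si](C)(C)C(C)(C)C)ccc1OCc1ccccc1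
F5 | step 7 | tert-butyl({(3R,4R)-4-[4-(benzyloxy)-3-methoxybenzyl]oxolan-3-yl}methoxy)dimethylsilane | COc1cc(C[C@H]2COC[C@@H]2CO[Si](C)(C)C(C)(C)C)ccc1OCc1ccccc1
F6 | step 14 | (4-hydroxy-3,5-dimethoxyphenyl)[(3R,4R)-4-(4-hydroxy-3-methoxybenzyl)oxolan-3-yl]methanone | COc1cc(C[C@H]2COC[C@@H]2C(=O)c2cc(OC)c(O)c(OC)c2)ccc1O
F7 | step 14 | {4-[(tert-butyldimethylsilyl)oxy]-3,5-dimethoxyphenyl}[(3R,4R)-4-{4-[(tert-butyldimethylsilyl)oxy]-3-methoxybenzyl}oxolan-3-yl]methanone | COc1cc(C[C@H]2COC[C@@H]2C(=O)c2cc(OC)c(O[Si](C)(C)C(C)(C)C)c(OC)c2)ccc1O[Si](C)(C)C(C)(C)C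
F8 | step 14 | (S)-{4-[(tert-butyldimethylsilyl)oxy]-3,5-dimethoxyphenyl}[(3R,4R)-4-{4-[(tert-butyldimethylsilyl)oxy]-3-methoxybenzyl}oxolan-3-yl]methanol | COc1cc(C[C@H]2COC[C@@H]2[C@H](O)c2cc(OC)c(O[Si](C)(C)C(C)(C)C)c(OC)c2)ccc1O[Si](C)(C)C(C)(C)C
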